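## The problem

Compound 16 is an open-chain 1,7-diarylheptane-3,5-diol. No ring has to be closed; the skeletal task is to lay a seven-carbon chain between a guaiacyl ring (ring A, 4-hydroxy-3-methoxyphenyl, on C1) and a syringyl ring (ring B, 4-hydroxy-3,5-dimethoxyphenyl, on C7). The two ends differ by one methoxy group, so the molecule is almost but not exactly C2-symmetric. A method that joins the halves without telling them apart would give two symmetric by-products that could hardly be separated from the mixed compound. The chain carries two stereocentres, C3 and C5, both S, as an anti 1,3-diol. Because they are 1,3-related, either can direct the other (hydroxyl-directed reduction of a β-hydroxy ketone), or both can be set by one chiral catalyst acting on a 1,3-dicarbonyl precursor. The fragile groups are the two electron-rich free phenols, which oxidise easily under basic aerobic conditions and would be acylated by any activated acid, and the β-oxygenated chain, which at the hydroxy-ketone level can dehydrate or undergo retro-aldol cleavage. The enabling feature is the single methylene C4 between the oxygen-bearing carbons C3 and C5. At the diketone oxidation level C4 is the central carbon of a 1,3-dicarbonyl, and C1–C3 and C5–C7 with their rings are two dihydrocinnamoyl units that map onto ferulic acid 1 and sinapic acid 5. The chain thus reads aryl-C3 + C1 + C3-aryl, and the one-carbon piece can be a malonate that gives up both carboxyl groups.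

## Retrosynthesis

**16 to 15 (the two phenolic O–benzyl bonds).** The phenols are masked as benzyl ethers in 15. Benzyl is preferred to silyl ethers, which would be at risk from imidazole and methanol in the chain-building step, and to alkyl ethers, which need harsh cleavage. The forward reaction is a neutral hydrogenolysis. It must spare the carbinol C–O bonds, which it should, since C3 and C5 are homobenzylic and not benzylic. The precursor is no smaller, but it is free of acidic, oxidisable groups.

**15 to 14 (the C3–H and C5–H bonds).** Removing the two carbinol hydrogens erases both stereocentres and leads to the achiral diketone 14. The neighbouring option, an aldol for one carbinol followed by a directed reduction for the other, needs two separate stereochemical events and a stoichiometric chiral controller. Here one catalyst, RuCl2[(S)-BINAP], is asked to set both centres, the second reduction being matched and chelation-guided to the anti diol. The forward reaction must deliver the S,S sense; this is expected for the (S)-ligand, because at both carbinols the C4 branch outranks the outer chain branch, as in simple dialkyl β-diketones.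

**14 to 9 + 4 + 8 (the C3–C4 and C4–C5 bonds).** Both bonds to the central methylene are cut. This leaves two acyl cations, available as the acyl imidazolides 4 and 8, and a methylene dianion, for which bis(trimethylsilyl) malonate 9 stands after loss of both carboxyl groups. Three neighbouring cuts were weighed:
- Cutting only C4–C5 would require a separately made methyl ketone and control over which side of it enolises.
- Cutting C1–C2 and C6–C7 would call for labile electron-rich benzylic halides and two alkylations with no means of telling the ends apart.
- Cutting C2–C3 by an aldol reaction would put C3 and C5 at the wrong oxidation level.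

The chosen cut removes the whole chain in one operation and leaves two near-identical C3 acids. The forward reaction must put two different acyl groups on one carbon in a fixed order without scrambling. An unprotected dicarboxylate was rejected as the C4 donor: its C–H acidity under MgCl2/Et3N is low, and it offers only temperature as a barrier between the two acylations. The silyl esters of 9 give normal malonate acidity and cannot lose CO2 until methanol is added. The second nucleophile therefore does not exist while the first acyl donor 4 is still present.

**4 to 3 and 8 to 7 (the acyl C–N bonds).** The imidazolides come from the acids 3 and 7 by activation with CDI. They are preferred to acid chlorides because the leaving group is a mild base that keeps the medium near neutral. The forward reaction only has to give material free of excess imidazole.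

**3 to 2 to 1 and 7 to 6 to 5 (the O–benzyl bond and the two side-chain C–H bonds).** The acids go back to dihydroferulic acid 2 and dihydrosinapic acid 6, and these to the commodity cinnamic acids 1 and 5. Hydrogenation is placed before benzylation so that Pd/C can be used without endangering a benzyl ether.

## Roads not taken

**Alternative 1:** The cut falls inside ring B, at C2–C3 and C5–C6 (C1 of the ring carrying the chain), so the syringyl ring is made last. The product of the key step would be A1, the acetonide of the (3S,5S)-diol with ring A benzylated and ring B as the free phenol. It would arise from 1,3-dimethoxyacetone A2 and the 2-substituted 3-(dimethylamino)acrolein A3, which carries the whole protected chain. A2 is deprotonated by KOtBu, one α-carbon adds to the aldehyde of A3, the other displaces dimethylamine at the enamine carbon, and loss of water aromatises the ring.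
- Merits: the two ends are distinguished by construction, so no symmetric by-product can form, and the syringyl phenol emerges unprotected. In cross-selectivity this road is better than the chosen one, which has to secure the same result by order of addition and a chemical gate.
- Weak points: it builds an arene that can be bought as 5. The anti diol must already be in place, so the stereochemical problem is only moved to an earlier, unspecified sequence. A3 requires α-formylation of an aldehyde at the end of a finished chiral chain bearing an acid-sensitive acetonide. The strongly basic condensation competes with self-condensation of A2.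
- Comparison: the chosen plan is far shorter. It makes the chain from two abundant acids in one operation and sets both stereocentres in one catalytic step.

**Alternative 2:** The cut is at the C3–O and C4–O bonds of an oxirane. The erythro (3S,4S,5S)-epoxy alcohol A4 would come from the racemic (E)-allylic alcohol A5 (carbinol at C5, alkene at C3=C4) by epoxidation with tBuOOH, Ti(OiPr)4 and L-(+)-DIPT. This converts the (5S) half of A5 and leaves the (5R) half. Hydride opening of A4 at C4 with NaAlH2(OCH2CH2OCH3)2 would then join the chosen route at 15.
- Merits: the face selection of this kinetic resolution is among the most reliable in asymmetric synthesis, and the erythro relation translates directly into the anti diol. In certainty of absolute configuration it is better than step 8 of the chosen plan, which rests on analogy.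
- Weak points: half of A5 is the wrong enantiomer by design. A5 needs its own C–C bond construction with redox adjustments on both arms. A regioselective epoxide opening is still required after the key step.
- Comparison: the chosen plan uses all of its material, needs no recycling or inversion, and reaches 15 in fewer operations.

**Alternative 3:** The cuts are C1–C2 and C6–C7. The product of the key step, A6, is identical with 15. It would come from the C2-symmetric (2R,4R)-1,2:4,5-diepoxypentane A7, opened at its two terminal carbons under CuI catalysis, first by the guaiacyl benzylic Grignard reagent A8 and then by its syringyl counterpart A9. The R descriptors of A7 become S only because the ranking of the neighbours changes.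
- Merits: the route is convergent, the configuration is fixed in A7 before the coupling, and no reduction is needed afterwards. In precedent for the key step and in certainty of configuration it is stronger than the chosen plan, whose key step is new as a one-flask sequence.
- Weak points: opening a symmetric bis-electrophile with two different nucleophiles is statistical and has no gate, so it meets the same separation problem. The electron-rich benzylic halides behind A8 and A9 are labile and prone to Wurtz coupling during Grignard formation. A7 is volatile, alkylating, and is itself normally obtained by asymmetric hydrogenation of a chlorinated C5 β-diketone, so the same type of reduction is only moved to an earlier stage.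
- Comparison: the chosen plan offers stable acyl donors from cheap acids, a chemical gate for cross-selectivity, and a stepwise fallback made of known reactions only.

Key step: step 7

Assumption: bis(trimethylsilyl) malonate 9 is treated as a purchased reagent, and the correlation of (S)-BINAP with the (3S,5S) diol in step 8 is an expectation by analogy with simple dialkyl β-diketones.

## Route

Step 1
Reactants: 1 ferulic acid [(E)-3-(4-hydroxy-3-methoxyphenyl)prop-2-enoic acid]
Product: 2 3-(4-hydroxy-3-methoxyphenyl)propanoic acid
Conditions: H2 (1 atm), 10% Pd/C, MeOH, rt
Reagents that add atoms: none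
Why: Heterogeneous hydrogenation of the conjugated C=C bond over Pd/C; arene, phenol and acid are inert under these conditions, and the reduction is placed before benzylation so that no benzyl ether meets Pd/C and H2 before the last step.

Step 2
Reactants: 2 3-(4-hydroxy-3-methoxyphenyl)propanoic acid
Product: 3 3-(4-benzyloxy-3-methoxyphenyl)propanoic acid
Conditions: BnBr (1.3 equiv), NaOH (3 equiv), EtOH/H2O, reflux; then aq. HCl to pH 2
Reagents that add atoms: benzyl bromide, BrCc1ccccc1
Why: Williamson ether synthesis on the phenoxide–carboxylate dianion, in which the phenoxide is the stronger nucleophile; any carboxylate benzylated in passing is saponified by the excess hydroxide at reflux, so acidification should return the free acid with only the phenol alkylated.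

Step 3
Reactants: 3 3-(4-benzyloxy-3-methoxyphenyl)propanoic acid
Product: 4 1-[3-(4-benzyloxy-3-methoxyphenyl)propanoyl]imidazole
Conditions: CDI (1.1 equiv), CH2Cl2, rt; quick cold-water wash, Na2SO4, concentrate
Reagents that add atoms: 1,1'-carbonyldiimidazole, O=C(n1ccnc1)n1ccnc1
Why: Activation of the acid by CDI through the acyl carboxy-imidazole mixed anhydride, which loses CO2 to give the acyl imidazolide; the cold wash removes the imidazole that could otherwise attack the silyl esters of 9 in step 7, and the benzyl ether is untouched.

Step 4
Reactants: 5 sinapic acid [(E)-3-(4-hydroxy-3,5-dimethoxyphenyl)prop-2-enoic acid]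
Product: 6 3-(4-hydroxy-3,5-dimethoxyphenyl)propanoic acid
Conditions: H2 (1 atm), 10% Pd/C, MeOH, rt
Reagents that add atoms: none
Why: The same alkene hydrogenation as in step 1; the additional methoxy group has no bearing on it.

Step 5
Reactants: 6 3-(4-hydroxy-3,5-dimethoxyphenyl)propanoic acid
Product: 7 3-(4-benzyloxy-3,5-dimethoxyphenyl)propanoic acid
Conditions: BnBr (2 equiv), NaOH (4 equiv), EtOH/H2O, reflux; then aq. HCl to pH 2
Reagents that add atoms: benzyl bromide, BrCc1ccccc1
Why: Williamson ether synthesis as in step 2; the 2,6-dimethoxyphenoxide is more hindered, hence the larger excess of BnBr and longer reflux, and ester formed in passing is again saponified in the same medium.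

Step 6
Reactants: 7 3-(4-benzyloxy-3,5-dimethoxyphenyl)propanoic acid
Product: 8 1-[3-(4-benzyloxy-3,5-dimethoxyphenyl)propanoyl]imidazole
Conditions: CDI (1.1 equiv), CH2Cl2, rt; quick cold-water wash, Na2SO4, concentrate
Reagents that add atoms: 1,1'-carbonyldiimidazole, O=C(n1ccnc1)n1ccnc1
Why: CDI activation as in step 3; the side-chain carboxyl is remote from the hindered ring positions, so the same behaviour is expected.

Step 7
Reactants: 9 bis(trimethylsilyl) malonate; 4 1-[3-(4-benzyloxy-3-methoxyphenyl)propanoyl]imidazole; 8 1-[3-(4-benzyloxy-3,5-dimethoxyphenyl)propanoyl]imidazole
Product: 14 1-(4-benzyloxy-3-methoxyphenyl)-7-(4-benzyloxy-3,5-dimethoxyphenyl)heptane-3,5-dione, via silyl acylmalonate 10 (not isolated), via acylmalonic acid 11 (not isolated), via magnesium β-keto carboxylate 12 (not isolated), via diacylacetic acid 13 (not isolated)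
Conditions: 9 (1.05 equiv), MgCl2 (2.5 equiv), Et3N (2.5 equiv), MeCN, 0 °C; 4 (1.0 equiv), 0 °C to rt; MeOH (2.1 equiv), 0 °C, then 40 °C until CO2 evolution ends; 8 (1.1 equiv), 40 °C; 1 M HCl work-up
Reagents that add atoms: none
Why: Proposed new method: soft enolisation of the silyl malonate 9 by MgCl2/Et3N gives a chelated magnesium enolate that is C-acylated by imidazolide 4 to the tricarbonyl 10, whose enolate is too stabilised to be acylated again and whose silyl esters cannot lose CO2; methanol then cleaves both silyl esters to 11, which decarboxylates on warming, and this loss of CO2 itself delivers the chelated magnesium enolate–carboxylate 12. Compound 12 is the keto analogue of a magnesium malonate half-ester enolate, so its C2 (the future C4) is acylated by imidazolide 8 to 13, and a second loss of CO2 gives the magnesium 1,3-diketonate of 14, a chelate that resists further acylation until the acidic work-up releases the diketone. The closest known reaction types are the acylation of bis(trimethylsilyl) malonate by acid chlorides under MgCl2/Et3N, which leads to β-keto acids, and the decarboxylative Claisen condensation of magnesium malonate half-esters with acyl imidazolides (Masamune–Brooks reaction); two such events on one carbon in one flask with two different acyl donors have not been shown. No ring is closed and no stereocentre is formed; the two new bonds are C3–C4 and C4–C5. The selectivity needed is cross-selectivity between two acyl donors that differ by one methoxy group, and it is secured by the order of addition and by a chemical gate: the second nucleophile 12 does not exist until methanol is added, by which time 4 should have been consumed by the slight excess of 9. The surplus of 9 ends as its desilylated magnesium dicarboxylate, whose low C–H acidity should keep it from competing with 12 for 8. Regiochemistry within 12 is fixed because only C2 lies between the ketone and the carboxylate.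

Step 8
Reactants: 14 1-(4-benzyloxy-3-methoxyphenyl)-7-(4-benzyloxy-3,5-dimethoxyphenyl)heptane-3,5-dione
Product: 15 (3S,5S)-1-(4-benzyloxy-3-methoxyphenyl)-7-(4-benzyloxy-3,5-dimethoxyphenyl)heptane-3,5-diol
Conditions: H2 (70 atm), RuCl2[(S)-BINAP] (1 mol %), MeOH/CH2Cl2, 50 °C
Reagents that add atoms: none
Why: Noyori asymmetric hydrogenation of a β-diketone: the first carbonyl is reduced through the chelated keto form under control of the (S)-BINAP ligand, and the resulting β-hydroxy ketone is reduced by the same catalyst in the matched, hydroxyl-chelated sense to the anti diol, so C3 and C5 should both be set as S by the catalyst, by analogy with pentane-2,4-dione, where the CH2C=O branch likewise outranks the alkyl branch. Minor enantiomer from the first reduction is channelled mainly into the syn diol, which should raise the enantiomeric purity of the anti isomer; aryl benzyl ethers are inert to RuCl2[(S)-BINAP] and H2.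

Step 9
Reactants: 15 (3S,5S)-1-(4-benzyloxy-3-methoxyphenyl)-7-(4-benzyloxy-3,5-dimethoxyphenyl)heptane-3,5-diol
Product: 16 (3S,5S)-1-(4-hydroxy-3-methoxyphenyl)-7-(4-hydroxy-3,5-dimethoxyphenyl)heptane-3,5-diol
Conditions: H2 (1 atm), 10% Pd/C, EtOAc/MeOH, rt
Reagents that add atoms: none
Why: Hydrogenolysis of the two aryl benzyl ethers over Pd/C under neutral conditions; the carbinols at C3 and C5 are homobenzylic, not benzylic, so their C–O bonds and configurations are not at risk.

## Compound list

1 | ferulic acid, (E)-3-(4-hydroxy-3-methoxyphenyl)prop-2-enoic acid | COc1cc(/C=C/C(=O)O)ccc1O | starting material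
2 | 3-(4-hydroxy-3-methoxyphenyl)propanoic acid | COc1cc(CCC(=O)O)ccc1O | intermediate
3 | 3-(4-benzyloxy-3-methoxyphenyl)propanoic acid | COc1cc(CCC(=O)O)ccc1OCc1ccccc1 | intermediate
4 | 1-[3-(4-benzyloxy-3-methoxyphenyl)propanoyl]imidazole | COc1cc(CCC(=O)n2ccnc2)ccc1OCc1ccccc1 | intermediate
5 | sinapic acid, (E)-3-(4-hydroxy-3,5-dimethoxyphenyl)prop-2-enoic acid | COc1cc(/C=C/C(=O)O)cc(OC)c1O | starting material
6 | 3-(4-hydroxy-3,5-dimethoxyphenyl)propanoic acid | COc1cc(CCC(=O)O)cc(OC)c1O | intermediate
7 | 3-(4-benzyloxy-3,5-dimethoxyphenyl)propanoic acid | COc1cc(CCC(=O)O)cc(OC)c1OCc1ccccc1 | intermediate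
8 | 1-[3-(4-benzyloxy-3,5-dimethoxyphenyl)propanoyl]imidazole | COc1cc(CCC(=O)n2ccnc2)cc(OC)c1OCc1ccccc1 | intermediate
9 | bis(trimethylsilyl) malonate | C[Si](C)(C)OC(=O)CC(=O)O[Si](C)(C)C | starting material
10 | bis(trimethylsilyl) 2-[3-(4-benzyloxy-3-methoxyphenyl)propanoyl]malonate (not isolated; present as its magnesium enolate) | COc1cc(CCC(=O)C(C(=O)O[Si](C)(C)C)C(=O)O[Si](C)(C)C)ccc1OCc1ccccc1 | intermediate
11 | 2-[3-(4-benzyloxy-3-methoxyphenyl)propanoyl]malonic acid (not isolated; present as its magnesium/triethylammonium salt) | COc1cc(CCC(=O)C(C(=O)O)C(=O)O)ccc1OCc1ccccc1 | intermediate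
12 | 5-(4-benzyloxy-3-methoxyphenyl)-3-oxopentanoic acid (not isolated; present as its magnesium enolate–carboxylate) | COc1cc(CCC(=O)CC(=O)O)ccc1OCc1ccccc1 | intermediate
13 | 2-[3-(4-benzyloxy-3,5-dimethoxyphenyl)propanoyl]-5-(4-benzyloxy-3-methoxyphenyl)-3-oxopentanoic acid (not isolated; racemic, enolised, present as its magnesium salt) | COc1cc(CCC(=O)C(C(=O)O)C(=O)CCc2cc(OC)c(OCc3ccccc3)c(OC)c2)ccc1OCc1ccccc1 | intermediate
14 | 1-(4-benzyloxy-3-methoxyphenyl)-7-(4-benzyloxy-3,5-dimethoxyphenyl)heptane-3,5-dione | COc1cc(CCC(=O)CC(=O)CCc2cc(OC)c(OCc3ccccc3)c(OC)c2)ccc1OCc1ccccc1 | intermediate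
15 | (3S,5S)-1-(4-benzyloxy-3-methoxyphenyl)-7-(4-benzyloxy-3,5-dimethoxyphenyl)heptane-3,5-diol | COc1cc(CC[C@H](O)C[C@@H](O)CCc2cc(OC)c(OCc3ccccc3)c(OC)c2)ccc1OCc1ccccc1 | intermediate
16 | (3S,5S)-1-(4-hydroxy-3-methoxyphenyl)-7-(4-hydroxy-3,5-dimethoxyphenyl)heptane-3,5-diol | COc1cc(CC[C@H](O)C[C@@H](O)CCc2cc(OC)c(O)c(OC)c2)ccc1O | target

## Step count and risks

Total step count: 9. Longest linear sequence: 6 steps (steps 1–3 or 4–6, then 7, 8 and 9).

**Step 7 (key step, proposed new method).**
- What may go wrong: premature loss of a silyl group during the first acylation, because the imidazole released can attack silicon. This would start decarboxylation while 4 is still present and scramble the two acyl donors, and the symmetric products could not be separated in practice. Excess MgCl2 and low temperature are meant to hold the released imidazole on the metal.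
- Further failure modes: loss of CO2 from 12 before it is acylated, methanolysis of 8 by residual methanol, and sluggish C-acylation by the mildly electrophilic imidazolides.
- Fallback (known reactions only), setting out from 4 and 7 and returning at 14: Masamune–Brooks reaction of 4 with mono-tert-butyl malonate (MgCl2, Et3N, MeCN) gives tert-butyl 5-(4-benzyloxy-3-methoxyphenyl)-3-oxopentanoate F1, which is isolated and purified. Acid 7 is converted by (COCl)2 and catalytic DMF into 3-(4-benzyloxy-3,5-dimethoxyphenyl)propanoyl chloride F2. The magnesium enolate of F1 (MgCl2, pyridine, CH2Cl2, 0 °C) is C-acylated by F2 to tert-butyl 2-[3-(4-benzyloxy-3,5-dimethoxyphenyl)propanoyl]-5-(4-benzyloxy-3-methoxyphenyl)-3-oxopentanoate F3. Catalytic TsOH in toluene at 80 °C removes isobutene to give the acid 13, which loses CO2 and returns to the route at 14. The same two bonds are made in the same order, but with an isolated β-keto ester between them, so cross-selectivity no longer depends on a gate.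

**Step 8.**
- What may go wrong: erosion of the anti selectivity in the second reduction, if the hydroxy ketone is hydrogenated outside the hydroxyl-chelated pathway at the temperature needed for full conversion. Acid-induced enol ether formation of the diketone in methanol could also stall the reduction. The sense of induction rests on analogy and would have to be confirmed on 15 or 16.
- Fallback, setting out from 14 and returning at 15: the two stereochemical events are separated. Hydrogenation with RuCl2[(S)-BINAP] is carried only as far as the β-hydroxy ketones (lower pressure, rt, one equivalent of H2). These are (5S)-1-(4-benzyloxy-3-methoxyphenyl)-7-(4-benzyloxy-3,5-dimethoxyphenyl)-5-hydroxyheptan-3-one F4 and its regioisomer (5S)-7-(4-benzyloxy-3-methoxyphenyl)-1-(4-benzyloxy-3,5-dimethoxyphenyl)-5-hydroxyheptan-3-one F5. The mixture is then reduced with Me4NBH(OAc)3 in MeCN/AcOH at −30 °C (Evans–Saksena reduction, intramolecular hydride delivery, 1,3-anti). Both regioisomers converge on 15, and the second centre is set by the substrate instead of the catalyst.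

**Step 5.**
- What may go wrong: incomplete O-alkylation of the hindered 2,6-dimethoxyphenoxide in the protic medium, with solvolysis of BnBr consuming the reagent.
- Fallback, setting out from 6 and returning at 7: exhaustive benzylation under aprotic conditions (BnBr, K2CO3, DMF, 60 °C) gives benzyl 3-(4-benzyloxy-3,5-dimethoxyphenyl)propanoate F6, which is isolated and then saponified (LiOH, THF/H2O, rt; aq. HCl) to 7.

## Further compounds

F1 | step 7 | tert-butyl 5-(4-benzyloxy-3-methoxyphenyl)-3-oxopentanoate | COc1cc(CCC(=O)CC(=O)OC(C)(C)C)ccc1OCc1ccccc1
F2 | step 7 | 3-(4-benzyloxy-3,5-dimethoxyphenyl)propanoyl chloride | COc1cc(CCC(Cl)=O)cc(OC)c1OCc1ccccc1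
F3 | step 7 | tert-butyl 2-[3-(4-benzyloxy-3,5-dimethoxyphenyl)propanoyl]-5-(4-benzyloxy-3-methoxyphenyl)-3-oxopentanoate | COc1cc(CCC(=O)C(C(=O)OC(C)(C)C)C(=O)CCc2cc(OC)c(OCc3ccccc3)c(OC)c2)ccc1OCc1ccccc1
F4 | step 8 | (5S)-1-(4-benzyloxy-3-methoxyphenyl)-7-(4-benzyloxy-3,5-dimethoxyphenyl)-5-hydroxyheptan-3-one | COc1cc(CCC(=O)C[C@@H](O)CCc2cc(OC)c(OCc3ccccc3)c(OC)c2)ccc1OCc1ccccc1
F5 | step 8 | (5S)-7-(4-benzyloxy-3-methoxyphenyl)-1-(4-benzyloxy-3,5-dimethoxyphenyl)-5-hydroxyheptan-3-one | COc1cc(CC[C@H](O)CC(=O)CCc2cc(OC)c(OCc3ccccc3)c(OC)c2)ccc1OCc1ccccc1
F6 | step 5 | benzyl 3-(4-benzyloxy-3,5-dimethoxyphenyl)propanoate | COc1cc(CCC(=O)OCc2ccccc2)cc(OC)c1OCc1ccccc1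
A1 | alternative 1 | (4S,6S)-4-[2-(4-benzyloxy-3-methoxyphenyl)ethyl]-6-[2-(4-hydroxy-3,5-dimethoxyphenyl)ethyl]-2,2-dimethyl-1,3-dioxane | COc1cc(CC[C@H](OC(C)(C)O2)C[C@@H]2CCc3cc(OC)c(O)c(OC)c3)ccc1OCc1ccccc1
A2 | alternative 1 | 1,3-dimethoxypropan-2-one | COCC(=O)COC
A3 | alternative 1 | 2-{2-[(4S,6S)-6-[2-(4-benzyloxy-3-methoxyphenyl)ethyl]-2,2-dimethyl-1,3-dioxan-4-yl]ethyl}-3-(dimethylamino)prop-2-enal | COc1cc(CC[C@H](OC(C)(C)O2)C[C@@H]2CCC(C=O)=CN(C)C)ccc1OCc1ccccc1
A4 | alternative 2 | (3S,4S,5S)-3,4-epoxy-1-(4-benzyloxy-3-methoxyphenyl)-7-(4-benzyloxy-3,5-dimethoxyphenyl)heptan-5-ol | COc1cc(CC[C@@H]2O[C@H]2[C@@H](O)CCc3cc(OC)c(OCc4ccccc4)c(OC)c3)ccc1OCc1ccccc1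
A5 | alternative 2 | racemic (E)-1-(4-benzyloxy-3-methoxyphenyl)-7-(4-benzyloxy-3,5-dimethoxyphenyl)hept-3-en-5-ol (target numbering) | COc1cc(CC/C=C/C(O)CCc2cc(OC)c(OCc3ccccc3)c(OC)c2)ccc1OCc1ccccc1
A6 | alternative 3 | (3S,5S)-1-(4-benzyloxy-3-methoxyphenyl)-7-(4-benzyloxy-3,5-dimethoxyphenyl)heptane-3,5-diol (identical with 15) | COc1cc(CC[C@H](O)C[C@@H](O)CCc2cc(OC)c(OCc3ccccc3)c(OC)c2)ccc1OCc1ccccc1
A7 | alternative 3 | (2R,4R)-1,2:4,5-diepoxypentane | C1O[C@@H]1C[C@@H]1CO1
A8 | alternative 3 | (4-benzyloxy-3-methoxybenzyl)magnesium chloride | COc1cc(C[Mg]Cl)ccc1OCc1ccccc1
A9 | alternative 3 | (4-benzyloxy-3,5-dimethoxybenzyl)magnesium chloride | COc1cc(C[Mg]Cl)cc(OC)c1OCc1ccccc1
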